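## The problem

The target is a resveratrol trimer. Labels used here: ring A is the indane arene; C1, C2 and C3 are the indane CH carbons bearing 4-hydroxyphenyl, ring C and Cm; Cm is the CH(4-hydroxyphenyl) carbon between C3 and ring B; ring B is the resorcinol ring between Cm and C3'; ring C is the benzofuran arene; C2' is the OCH(4-hydroxyphenyl) and C3' the CH(ring B) carbon of the dihydrofuran. The indane, an eight-membered ring (C2, C3, Cm, two carbons of ring B, C3', two carbons of ring C) and a trans-2-aryl-2,3-dihydrobenzofuran share edges, so the medium ring cannot be made apart from its neighbours. Reading the SMILES gives C1 R, C2 S, C3 R, Cm R, C3' R, C2' R: the indane is 1,2-cis/2,3-trans and C2'/C3' are trans. The 1,2-cis relation is the less stable one, so C1 must be set kinetically. C2' can control C3', and C3 can control C2 (trans by equilibration), then C1 and Cm. The pair C2'/C3' and the set C1–C3 lie on opposite sides of ring C and cannot control each other, so two independent absolute inputs are needed. The eight phenols are carried as methyl ethers. The benzylic aryl ether C2'–O is the fragile group: strong acid ionises it and hydrogenolysis would cleave it. The enabling feature is that C2', with its aryl group and its ether oxygen on ring C, is C2 of a flavanone, and C3' is bonded to the ring-C carbon that carries the flavanone carbonyl. A 1,2-shift of that ring-C carbon from the carbonyl carbon to the α-carbon therefore makes the C3'–ring C bond, contracts the pyranone to the dihydrofuran and leaves a carboxyl group on C3', where ring B has to be attached.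

## Retrosynthesis

**29 from 28.** The eight O–methyl bonds are cut last. Methyl ethers survive organometallic reagents, palladium and nickel catalysis and the acidic steps. Benzyl ethers are excluded because their hydrogenolysis would endanger C2'–O. The forward step is a BBr3 demethylation that must leave the dihydrofuran closed.

**28 from 27 (and 27 from 26 and 22).** The Cm–ring B bond is cut. Closing the eight-membered ring here needs only a 4-methoxybenzylic cation next to a resorcinol dimethyl ether that has two equivalent ortho positions. Closing at C2–ring C instead would require the Cm–ring B bond to be made intermolecularly, with no control of site among three electron-rich arenes. The precursor 27 is an open carbinol whose Cm configuration is irrelevant. The forward reaction must close an eight-membered ring and fix Cm. Attack on ring C would give a trans-fused bicyclo[3.3.0] system and is not expected. The cation should react with its aryl group eclipsing C3–H, and ring B can reach only the face on the C2 side, which corresponds to the required Cm configuration. Carbinol 27 comes from aldehyde 26 and Grignard reagent 22; 26 comes from alcohol 25 and silyl ether 24.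

**24 from 21 and 22 (through 23).** The C1–aryl and C1–H bonds are cut back to ketone 21. Hydrogenation of a C1=C2 indene would add hydrogen anti to the C3 substituent and give the all-cis indane. Hydride delivery to a C1 cation anti to ring C on C2 gives the 1,2-cis/2,3-trans pattern. This must come before any chemistry at Cm: with a C1 ketone still present, ionisation at Cm would open a path to a conjugated indenone and erase C2 and C3.

**21 from 12 and 20.** The C2–ring C bond is cut. This is the convergent joint between two enantioenriched halves, the aryl chloride 12 and the indanone 20, made by palladium-catalysed α-arylation. C2 is acidic in the product and settles trans to C3. C3 carries a silyloxymethyl group and no acidic hydrogen, so it keeps its configuration under base. An ester at C3 would be shorter but would racemise.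

**20 from 18, 18 from 15, 15 from 13 and 14.** The indanone is opened at the aryl–carbonyl bond (Friedel–Crafts acylation of a symmetric 3,5-dimethoxyphenyl group, no regiochemical issue). The benzylic stereocentre goes back to a rhodium-catalysed conjugate addition of boronic acid 14 to butenolide 13. The lactone oxygen becomes the protected hydroxymethyl group that is later oxidised to the Cm aldehyde.

**12 from 10 and 11 (10 from 9).** The C3'–ring B bond is cut to a carboxylic acid and an aryl bromide. The acid is what the ring contraction leaves on C3'. Its radical is planar, so C3' is reset trans to the C2' aryl group whatever the ester configuration was. The chloride on ring C must survive this nickel-catalysed step, which is why chlorine rather than bromine marks the later C2 attachment.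

**9 from 7.** The C3'–ring C bond is cut by reversing an oxidative 1,2-shift, which leads back to the (R)-flavanone 7. One stereocentre, set by catalysis, then carries the whole dihydrobenzofuran.

**7 from 5 and 6; 5 from 3; 3 from 1.** The flavanone comes from asymmetric conjugate addition of boronic acid 6 to chromone 5. The chromone comes from the ortho-hydroxyacetophenone 3 through enaminone 4. Ketone 3 is made from the symmetric dimethyl ether 1 rather than from a mono-phenol: acylation of 1 can give only two regioisomers, and the ortho hydroxyl is then freed by chelation-controlled demethylation via 2.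

## Roads not taken

Alternative 1: Ring A is built last on the indane side by benzannulation. The cut removes four C–C bonds of ring A. In the forward step, irradiation of the cyclopentenyl diazomethyl ketone A1 gives a ketene by Wolff rearrangement. This ketene adds the siloxyalkyne A2, and ring opening and 6π closure give the resorcinol mono-silyl ether A3. Its merits are real: the three indane stereocentres are set on a cyclopentene before the arene exists, so the 1,2-cis relation never depends on a benzylic cation. Ring A also arrives with its two oxygens differentiated. In this respect it is better than the chosen plan, which relies on facial control in a hydride transfer. Its weak points are that A1, a tetrasubstituted cyclopentene with four stereocentres and a diazo ketone, is itself a long synthesis. After A3, the whole dihydrobenzofuran (C2', C3', the ether oxygen, ring B) and the eight-membered ring still have to be built at a hindered ortho position of a dimethoxyphenyl group. The hardest part is therefore postponed. The chosen plan sets against this a complete, enantioenriched dihydrobenzofuran in six steps and a convergent union.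

Alternative 2: Both bonds from ring B (to C3' and to Cm) are cut. Fluoride releases the aryne from the silylaryl triflate A5, and the aryne inserts into the C–C(=O) bond of the cyclic β-keto ester A4. This expands the six-membered ring to the eight-membered ketone A6. The medium ring is thus made by ring expansion and ring B is attached by two bonds at once, with regiochemistry set by the methoxy group next to the aryne. This is a better answer to the eight-membered ring than the direct closure of the chosen plan. The costs come afterwards and before. A4 is a hindered tetracyclic keto ester that already needs the full indane. In A6 one of the two methyl ethers on ring C must be freed selectively among eight to close the dihydrofuran. C2' must be grown from the ester with trans control. Cm needs aryl addition and deoxygenation inside the medium ring with uncertain facial control. The chosen plan has the ether oxygen differentiated from the start (it is the flavanone oxygen) and fixes C2'/C3' early, at the price of a Friedel–Crafts closure of the eight-membered ring.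

Alternative 3: Ring C is made from a 2-pyrone. The two ring-C bonds flanking the alkyne carbons are cut. On heating, the tethered silylalkyne of the 3-pyronyl ether A7 adds across C3 and C6 of the pyrone, CO2 is lost, and the dihydrobenzofuran A8 results with ring C and the dihydrofuran closed together. The conditions are neutral, there is no migration selectivity to worry about, and the regiochemistry of ring C is unambiguous; in these respects it is cleaner than the rearrangement chosen here. Its weak points are specific to this target. A8 lacks the oxygen on ring C, which would need a later C–H oxidation. The aryl–silicon bond must be turned into a coupling handle by ipso-halogenation in the presence of more electron-rich arenes. A7 requires a stereodefined anti-1,2-diaryl propargylic ether of 3-hydroxy-2-pyrone, whose benzylic ether and propargylic centre must survive prolonged heating. A8 is the same kind of building block as 12, so the later steps would be equal. The chosen plan reaches 12 with the ring-C oxygen and the chloride in place and with one catalytic asymmetric step.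

Key step: step 4

Assumption: the sense of induction in steps 3 and 7 is taken from the usual models for the named ligands; if either is opposite, the enantiomeric ligand is used.

## Steps

Step 1
Reactants: 1 1-chloro-3,5-dimethoxybenzene
Product: 3 1-(2-chloro-6-hydroxy-4-methoxyphenyl)ethan-1-one, via dimethoxy ketone 2 (not isolated)
Conditions: AcCl, AlCl3 (3 equiv), CH2Cl2, 0 °C then reflux
Reagents that add atoms: acetyl chloride CC(=O)Cl
Why: Friedel–Crafts acylation should occur para to one methoxy group and ortho to chlorine rather than at the more hindered position between the two methoxy groups; excess AlCl3 then cleaves only the methoxy group ortho to the new ketone through the chelate (chelation-controlled demethylation).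

Step 2
Reactants: 3 1-(2-chloro-6-hydroxy-4-methoxyphenyl)ethan-1-one
Product: 5 5-chloro-7-methoxy-4H-chromen-4-one, via enaminone 4 (not isolated)
Conditions: Me2NCH(OMe)2, toluene, 100 °C; then conc. HCl, CH2Cl2, 40 °C
Reagents that add atoms: N,N-dimethylformamide dimethyl acetal COC(OC)N(C)C
Why: Condensation of the methyl ketone with the formamide acetal gives the enaminone, and acid-promoted addition of the phenol with loss of dimethylamine closes the chromone (enaminone route to chromones).

Step 3
Reactants: 5 5-chloro-7-methoxy-4H-chromen-4-one; 6 4-methoxyphenylboronic acid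
Product: 7 (R)-5-chloro-7-methoxy-2-(4-methoxyphenyl)chroman-4-one
Conditions: Pd(OCOCF3)2 (5 mol%), (S)-t-BuPyOx (6 mol%), NH4PF6, H2O, ClCH2CH2Cl, 60 °C
Reagents that add atoms: none
Why: Asymmetric conjugate addition of an arylboronic acid catalysed by cationic divalent palladium with a pyridine-oxazoline ligand; insertion of the C2=C3 bond into the aryl–palladium bond on one enantioface sets C2 as R, and protonation of the palladium enolate by water releases the flavanone. The aryl chloride is inert to divalent palladium.

Step 4
Reactants: 7 (R)-5-chloro-7-methoxy-2-(4-methoxyphenyl)chroman-4-one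
Product: 9 methyl (2R,3R)-4-chloro-6-methoxy-2-(4-methoxyphenyl)-2,3-dihydrobenzofuran-3-carboxylate, via enol ether 8 (not isolated)
Conditions: PhI(OAc)2, H2SO4, HC(OMe)3, rt
Reagents that add atoms: trimethyl orthoformate COC(OC)OC
Why: Acid and the orthoformate turn the ketone of 7 into enol ether 8, which the electrophilic iodane attacks at C3 on the face anti to the C2 aryl group while methanol re-forms the ketal at C4. With the C3–iodine bond equatorial, the C4–C4a bond is antiperiplanar to it, and the ring-C carbon C4a, activated by the para methoxy group, migrates from C4 to C3 through a bridged phenonium-type ion as iodobenzene leaves; the dimethoxycarbenium ion left at C4 loses a methyl group to give the ester. The closest known reaction is this very one, the oxidative ring contraction of flavanones by PhI(OAc)2 or Tl(NO3)3 in trimethyl orthoformate, a cyclic case of the oxidative 1,2-aryl shift of aryl ketones to arylacetic esters. The dihydrofuran ring is closed by contraction of the six-membered pyranone (1,2-shift of a ring bond), not by cyclisation. The new centre C3 forms with inversion at the carbon that bore iodine, which places the ester trans to the C2 aryl group (3R); C2 is not involved and stays R. The step needs migration of ring C in preference to the shift of the 4-methoxyphenyl group from C2 to C3 (isoflavone pathway) and to elimination (flavone); the diequatorial arrangement of aryl group and iodane, which aligns only the ring bond, and the methoxy group para to C4a secure this. It also needs the C2–O bond to stay closed, which the non-basic medium at room temperature favours.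

Step 5
Reactants: 9 methyl (2R,3R)-4-chloro-6-methoxy-2-(4-methoxyphenyl)-2,3-dihydrobenzofuran-3-carboxylate
Product: 10 (2R,3R)-4-chloro-6-methoxy-2-(4-methoxyphenyl)-2,3-dihydrobenzofuran-3-carboxylic acid
Conditions: Me3SnOH, ClCH2CH2Cl, 80 °C; then aq. HCl wash
Reagents that add atoms: trimethyltin hydroxide C[Sn](C)(C)O
Why: Me3SnOH cleaves the methyl ester under neutral conditions, which avoids the ester enolate that would open the dihydrofuran by β-elimination of the phenoxide; C2 is untouched.

Step 6
Reactants: 10 (2R,3R)-4-chloro-6-methoxy-2-(4-methoxyphenyl)-2,3-dihydrobenzofuran-3-carboxylic acid; 11 1-bromo-3,5-dimethoxybenzene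
Product: 12 (2R,3R)-4-chloro-3-(3,5-dimethoxyphenyl)-6-methoxy-2-(4-methoxyphenyl)-2,3-dihydrobenzofuran
Conditions: Ir[dF(CF3)ppy]2(dtbbpy)PF6 (1 mol%), NiCl2(dme) (10 mol%), dtbbpy, Cs2CO3, DMF, blue LEDs, rt
Reagents that add atoms: none
Why: Metallaphotoredox decarboxylative arylation: the excited iridium complex oxidises the carboxylate, loss of CO2 gives the planar benzylic C3 radical, and nickel, which inserts into the aryl bromide far faster than into the hindered aryl chloride, couples the two. The aryl group is delivered anti to the C2 aryl group, so C3' becomes R (trans) whatever the configuration of the acid.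

Step 7
Reactants: 13 furan-2(5H)-one; 14 3,5-dimethoxyphenylboronic acid
Product: 15 (S)-4-(3,5-dimethoxyphenyl)dihydrofuran-2(3H)-one
Conditions: [Rh(OH)((S)-binap)]2 (3 mol%), dioxane/H2O (10:1), 40 °C
Reagents that add atoms: none
Why: Rhodium-catalysed asymmetric 1,4-addition of an arylboronic acid to an unsaturated lactone (Hayashi–Miyaura reaction); the binap–rhodium aryl adds to one enantioface and sets the benzylic centre as S, which becomes C3 of the indane.

Step 8
Reactants: 15 (S)-4-(3,5-dimethoxyphenyl)dihydrofuran-2(3H)-one
Product: 18 (S)-4-(tert-butyldiphenylsilyloxy)-3-(3,5-dimethoxyphenyl)butanoic acid, via potassium hydroxy carboxylate 16 (not isolated), via bis-silyl compound 17 (not isolated)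
Conditions: KOH, MeOH/H2O, rt, evaporate; TBDPSCl, imidazole, DMF, rt; K2CO3, MeOH/THF/H2O, rt
Reagents that add atoms: potassium hydroxide [K+].[OH-]; tert-butyl(chloro)diphenylsilane CC(C)(C)[Si](Cl)(c1ccccc1)c1ccccc1
Why: Saponification, silylation of both oxygens and selective hydrolysis of the labile silyl ester is the standard way from a γ-lactone to a silyloxy acid; the medium stays basic until the alcohol is silylated, which prevents relactonisation, and the stereocentre is not involved.

Step 9
Reactants: 18 (S)-4-(tert-butyldiphenylsilyloxy)-3-(3,5-dimethoxyphenyl)butanoic acid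
Product: 20 (S)-3-[(tert-butyldiphenylsilyloxy)methyl]-5,7-dimethoxyindan-1-one, via mixed anhydride 19 (not isolated)
Conditions: (CF3CO)2O, CH2Cl2, 0 °C to rt
Reagents that add atoms: none
Why: Intramolecular Friedel–Crafts acylation through the mixed trifluoroacetic anhydride; the position attacked is ortho to the chain and ortho/para to the methoxy groups (both ortho positions are equivalent). No strong Lewis acid is present, which should keep the silyl ether from attacking the acyl group.

Step 10
Reactants: 20 (S)-3-[(tert-butyldiphenylsilyloxy)methyl]-5,7-dimethoxyindan-1-one; 12 (2R,3R)-4-chloro-3-(3,5-dimethoxyphenyl)-6-methoxy-2-(4-methoxyphenyl)-2,3-dihydrobenzofuran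
Product: 21 (2R,3S)-3-[(tert-butyldiphenylsilyloxy)methyl]-2-[(2R,3R)-3-(3,5-dimethoxyphenyl)-6-methoxy-2-(4-methoxyphenyl)-2,3-dihydrobenzofuran-4-yl]-5,7-dimethoxyindan-1-one
Conditions: Pd2(dba)3 (2.5 mol%), XPhos (6 mol%), NaOtBu, toluene, 80 °C; aq. NH4Cl
Reagents that add atoms: none
Why: Palladium-catalysed α-arylation of a ketone enolate with an aryl chloride; the bulky biaryl phosphine allows oxidative addition of the hindered chloride to zerovalent palladium. The product is deprotonated as it forms, and protonation with equilibration at the acidic C2 gives the 2,3-trans ketone; C3 has no acidic hydrogen and keeps its configuration.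

Step 11
Reactants: 21 (2R,3S)-3-[(tert-butyldiphenylsilyloxy)methyl]-2-[(2R,3R)-3-(3,5-dimethoxyphenyl)-6-methoxy-2-(4-methoxyphenyl)-2,3-dihydrobenzofuran-4-yl]-5,7-dimethoxyindan-1-one; 22 4-methoxyphenylmagnesium bromide
Product: 23 1-(4-methoxyphenyl)indan-1-ol derived from 21 (tertiary carbinol)
Conditions: CeCl3, THF, −78 °C to 0 °C
Reagents that add atoms: none
Why: Organocerium reagents add to hindered, easily enolised ketones where Grignard reagents mainly deprotonate (1,2-addition); the configuration of the carbinol centre is of no consequence because it is ionised in step 12.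

Step 12
Reactants: 23 1-(4-methoxyphenyl)indan-1-ol derived from 21 (tertiary carbinol)
Product: 24 (1R,2R,3S)-1-(4-methoxyphenyl)indane silyl ether (1,2-cis and 2,3-trans)
Conditions: Et3SiH, CF3CO2H, CH2Cl2, −40 °C to 0 °C
Reagents that add atoms: none
Why: Ionic hydrogenation: acid ionises the tertiary, doubly benzylic alcohol and triethylsilane delivers hydride to the planar C1 cation on the face anti to ring C at C2, which places the C1 aryl group cis to ring C. At low temperature the secondary benzylic ether C2'–O and the silyl ether should not ionise.

Step 13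
Reactants: 24 (1R,2R,3S)-1-(4-methoxyphenyl)indane silyl ether (1,2-cis and 2,3-trans)
Product: 25 primary alcohol (C3–CH2OH)
Conditions: Bu4NF, THF, rt
Reagents that add atoms: none
Why: Fluoride cleaves the silyl ether; no stereocentre is affected.

Step 14
Reactants: 25 primary alcohol (C3–CH2OH)
Product: 26 aldehyde (C3–CHO)
Conditions: Dess–Martin periodinane, CH2Cl2, 0 °C
Reagents that add atoms: none
Why: Dess–Martin oxidation of a primary alcohol under non-basic conditions; if C3 epimerises through the enol, the 2,3-trans aldehyde is the more stable isomer, so the required configuration is kept.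

Step 15
Reactants: 26 aldehyde (C3–CHO); 22 4-methoxyphenylmagnesium bromide
Product: 27 secondary carbinol C3–CH(OH)(4-methoxyphenyl) as both epimers at the carbinol carbon
Conditions: THF, −78 °C
Reagents that add atoms: none
Why: Grignard 1,2-addition to the aldehyde at low temperature; both carbinol epimers are acceptable because Cm is ionised in the next step.

Step 16
Reactants: 27 secondary carbinol C3–CH(OH)(4-methoxyphenyl) as both epimers at the carbinol carbon
Product: 28 octa-O-methyl derivative of the target
Conditions: TsOH·H2O (10 mol%), (CF3)2CHOH/CH2Cl2, high dilution, 0 °C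
Reagents that add atoms: none
Why: Intramolecular Friedel–Crafts alkylation: acid in an ionising fluoro alcohol converts the 4-methoxybenzylic alcohol into the Cm cation, which ring B attacks ortho to C3' to close the eight-membered ring. The cation should react with its aryl group eclipsing C3–H (allylic strain), and ring B, tethered through C2, reaches only the face on the C2 side, which gives Cm as R. Closure onto ring C would need a trans-fused bicyclo[3.3.0] system.

Step 17
Reactants: 28 octa-O-methyl derivative of the target
Product: 29 target
Conditions: BBr3, CH2Cl2, −78 °C to rt; then H2O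
Reagents that add atoms: none
Why: BBr3 cleaves all eight aryl methyl ethers (Lewis acid–base complex, then bromide attack at methyl); this is the usual deprotection of permethylated resveratrol oligomers with trans-2-aryl-dihydrobenzofurans, and no stereocentre is touched.

## Compound list

In the names below, DHB stands for the (2R,3R)-3-(3,5-dimethoxyphenyl)-6-methoxy-2-(4-methoxyphenyl)-2,3-dihydrobenzofuran-4-yl group. Indanes 23–27 use the target numbering (C1 aryl, C2 DHB, C3 one-carbon branch, methoxy groups at C5 and C7).

1 | 1-chloro-3,5-dimethoxybenzene | COc1cc(Cl)cc(OC)c1 | starting material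
2 | 1-(2-chloro-4,6-dimethoxyphenyl)ethan-1-one | CC(=O)c1c(Cl)cc(OC)cc1OC | intermediate
3 | 1-(2-chloro-6-hydroxy-4-methoxyphenyl)ethan-1-one | CC(=O)c1c(O)cc(OC)cc1Cl | intermediate
4 | (E)-1-(2-chloro-6-hydroxy-4-methoxyphenyl)-3-(dimethylamino)prop-2-en-1-one | CN(C)/C=C/C(=O)c1c(O)cc(OC)cc1Cl | intermediate
5 | 5-chloro-7-methoxy-4H-chromen-4-one | O=c1ccoc2cc(OC)cc(Cl)c12 | intermediate
6 | 4-methoxyphenylboronic acid | COc1ccc(B(O)O)cc1 | starting material
7 | (R)-5-chloro-7-methoxy-2-(4-methoxyphenyl)chroman-4-one | O=C1C[C@H](c2ccc(OC)cc2)Oc2cc(OC)cc(Cl)c21 | intermediate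
8 | (R)-5-chloro-4,7-dimethoxy-2-(4-methoxyphenyl)-2H-chromene | COC1=C[C@H](c2ccc(OC)cc2)Oc2cc(OC)cc(Cl)c21 | intermediate
9 | methyl (2R,3R)-4-chloro-6-methoxy-2-(4-methoxyphenyl)-2,3-dihydrobenzofuran-3-carboxylate (2,3-trans) | COC(=O)[C@H]1[C@H](c2ccc(OC)cc2)Oc2cc(OC)cc(Cl)c21 | intermediate
10 | (2R,3R)-4-chloro-6-methoxy-2-(4-methoxyphenyl)-2,3-dihydrobenzofuran-3-carboxylic acid | OC(=O)[C@H]1[C@H](c2ccc(OC)cc2)Oc2cc(OC)cc(Cl)c21 | intermediate
11 | 1-bromo-3,5-dimethoxybenzene | COc1cc(Br)cc(OC)c1 | starting material
12 | (2R,3R)-4-chloro-3-(3,5-dimethoxyphenyl)-6-methoxy-2-(4-methoxyphenyl)-2,3-dihydrobenzofuran (2,3-trans) | COc1cc(OC)cc(c1)[C@H]1[C@H](c2ccc(OC)cc2)Oc2cc(OC)cc(Cl)c21 | intermediate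
13 | furan-2(5H)-one | O=C1OCC=C1 | starting material
14 | 3,5-dimethoxyphenylboronic acid | COc1cc(OC)cc(B(O)O)c1 | starting material
15 | (S)-4-(3,5-dimethoxyphenyl)dihydrofuran-2(3H)-one | O=C1C[C@@H](c2cc(OC)cc(OC)c2)CO1 | intermediate
16 | potassium (S)-3-(3,5-dimethoxyphenyl)-4-hydroxybutanoate | [K+].[O-]C(=O)C[C@@H](c1cc(OC)cc(OC)c1)CO | intermediate
17 | tert-butyldiphenylsilyl (S)-4-(tert-butyldiphenylsilyloxy)-3-(3,5-dimethoxyphenyl)butanoate | CC(C)(C)[Si](c1ccccc1)(c1ccccc1)OC(=O)C[C@@H](c1cc(OC)cc(OC)c1)CO[Si](c1ccccc1)(c1ccccc1)C(C)(C)C | intermediate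
18 | (S)-4-(tert-butyldiphenylsilyloxy)-3-(3,5-dimethoxyphenyl)butanoic acid | OC(=O)C[C@@H](c1cc(OC)cc(OC)c1)CO[Si](c1ccccc1)(c1ccccc1)C(C)(C)C | intermediate
19 | (S)-4-(tert-butyldiphenylsilyloxy)-3-(3,5-dimethoxyphenyl)butanoic trifluoroacetic anhydride | FC(F)(F)C(=O)OC(=O)C[C@@H](c1cc(OC)cc(OC)c1)CO[Si](c1ccccc1)(c1ccccc1)C(C)(C)C | intermediate
20 | (S)-3-[(tert-butyldiphenylsilyloxy)methyl]-5,7-dimethoxyindan-1-one | O=C1C[C@H](CO[Si](c3ccccc3)(c3ccccc3)C(C)(C)C)c2cc(OC)cc(OC)c21 | intermediate
21 | (2R,3S)-3-[(tert-butyldiphenylsilyloxy)methyl]-2-DHB-5,7-dimethoxyindan-1-one (2,3-trans) | O=C1[C@@H](c2cc(OC)cc3O[C@@H](c4ccc(OC)cc4)[C@H](c4cc(OC)cc(OC)c4)c23)[C@H](CO[Si](c2ccccc2)(c2ccccc2)C(C)(C)C)c2cc(OC)cc(OC)c21 | intermediate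
22 | 4-methoxyphenylmagnesium bromide | COc1ccc([Mg]Br)cc1 | starting material
23 | (1R,2R,3S)-3-[(tert-butyldiphenylsilyloxy)methyl]-2-DHB-5,7-dimethoxy-1-(4-methoxyphenyl)indan-1-ol (aryl group expected anti to ring C; either C1 epimer serves) | O[C@@]1(c2ccc(OC)cc2)[C@@H](c2cc(OC)cc3O[C@@H](c4ccc(OC)cc4)[C@H](c4cc(OC)cc(OC)c4)c23)[C@H](CO[Si](c2ccccc2)(c2ccccc2)C(C)(C)C)c2cc(OC)cc(OC)c21 | intermediate
24 | (1R,2R,3S)-3-[(tert-butyldiphenylsilyloxy)methyl]-2-DHB-5,7-dimethoxy-1-(4-methoxyphenyl)indane (1,2-cis, 2,3-trans) | COc1ccc(cc1)[C@H]1[C@@H](c2cc(OC)cc3O[C@@H](c4ccc(OC)cc4)[C@H](c4cc(OC)cc(OC)c4)c23)[C@H](CO[Si](c2ccccc2)(c2ccccc2)C(C)(C)C)c2cc(OC)cc(OC)c21 | intermediate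
25 | [(1S,2R,3R)-2-DHB-4,6-dimethoxy-3-(4-methoxyphenyl)indan-1-yl]methanol, i.e. the C3–CH2OH compound (1R,2R,3S in target numbering) | COc1ccc(cc1)[C@H]1[C@@H](c2cc(OC)cc3O[C@@H](c4ccc(OC)cc4)[C@H](c4cc(OC)cc(OC)c4)c23)[C@H](CO)c2cc(OC)cc(OC)c21 | intermediate
26 | the corresponding C3 carbaldehyde (1R,2R,3S in target numbering) | COc1ccc(cc1)[C@H]1[C@@H](c2cc(OC)cc3O[C@@H](c4ccc(OC)cc4)[C@H](c4cc(OC)cc(OC)c4)c23)[C@H](C=O)c2cc(OC)cc(OC)c21 | intermediate
27 | (4-methoxyphenyl)[(1R,2R,3S, target numbering)-2-DHB-5,7-dimethoxy-1-(4-methoxyphenyl)indan-3-yl]methanol, both epimers at the carbinol carbon | COc1ccc(cc1)[C@H]1[C@@H](c2cc(OC)cc3O[C@@H](c4ccc(OC)cc4)[C@H](c4cc(OC)cc(OC)c4)c23)[C@H](C(O)c2ccc(OC)cc2)c2cc(OC)cc(OC)c21 | intermediate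
28 | octa-O-methyl derivative of the target (C1 R, C2 S, C3 R, Cm R, C3' R, C2' R) | COc1ccc([C@@H]2c3c(OC)cc(OC)cc3[C@H]3[C@H](c4ccc(OC)cc4)c4c(OC)cc(OC)cc4[C@@H]4c5c(cc(OC)cc5[C@H]23)O[C@H]4c2ccc(OC)cc2)cc1 | intermediate
29 | target (C1 R, C2 S, C3 R, Cm R, C3' R, C2' R) | Oc1ccc([C@@H]2c3c(O)cc(O)cc3[C@H]3[C@H](c4ccc(O)cc4)c4c(O)cc(O)cc4[C@@H]4c5c(cc(O)cc5[C@H]23)O[C@H]4c2ccc(O)cc2)cc1 | target

## Step count and least certain steps

Total: 17 steps. Longest linear sequence: 14 steps (steps 1–6, then 10–17); the indanone branch (steps 7–9) joins at step 10.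

**Step 4 (key step).** The process most likely to fail is the competing 1,2-shift of the 4-methoxyphenyl group from C2 to C3, which leads toward an isoflavone; that aryl group is itself a good migrator. Dehydrogenation to the flavone, or acid-induced opening of the pyranone with loss of enantiopurity, could also intervene. The fallback keeps the same disconnection but makes the same ring-C carbon migrate in a Wolff rearrangement. It sets out from 7. Nitrosation at C3 with isoamyl nitrite and HCl gives the 3-hydroxyimino flavanone F1. Chloramine converts it to the 3-diazo flavanone F2 (Forster reaction). Irradiation in methanol contracts the ring through the ketene and gives ester 9 together with its cis epimer F3, and NaOMe in methanol equilibrates F3 to 9, where the route is rejoined.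

**Step 16.** Closure of an eight-membered ring is slow. The cation may instead lose a proton to the C3=Cm alkene (which would scramble C3), react intermolecularly, or survive long enough for the C2'–O bond to ionise; facial control at Cm is a prediction. The fallback closes the ring by acylation. It sets out from 25. Oxidation with TEMPO and PhI(OAc)2 in aqueous acetonitrile gives the C3 carboxylic acid F4. (CF3CO)2O brings about Friedel–Crafts acylation of ring B to the eight-membered aryl ketone F5. The cerium reagent from 22 and CeCl3 adds to give the tertiary carbinol F6. Ionic hydrogenation with Et3SiH and CF3CO2H then delivers hydride to the cyclic cation and returns to the route at 28. The facial preference of that hydride transfer would have to be established.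

**Step 12.** The C1 cation may lose a proton to the indene and be re-protonated, which erodes C2. Hydride may also be delivered with poor facial selectivity, and ring B may capture the cation reversibly. The fallback replaces the cation by a directed hydrogenation and also bypasses step 11. It sets out from 21. KN(SiMe3)2 and PhNTf2 give the indenyl triflate F7. Suzuki–Miyaura coupling with 6 (Pd(PPh3)4, aqueous K3PO4, mild temperature to spare the acidic indene hydrogen) gives the 1-aryl indene F8. Bu4NF frees the indenyl methanol F9. Hydrogenation with [Ir(cod)(PCy3)(py)]PF6 and H2, directed by the hydroxyl group, adds both hydrogens on the face of the hydroxymethyl group and returns to the route at 25.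

**Step 6.** The electron-rich aryl bromide may couple inefficiently, so the benzylic radical may be reduced or dimerise. Nickel may also begin to insert into the aryl chloride, and trans selectivity may be incomplete. The fallback separates activation from coupling. It sets out from 10. N-hydroxyphthalimide and diisopropylcarbodiimide give the redox-active ester F10. This is coupled under NiCl2(dme)/dtbbpy catalysis with (3,5-dimethoxyphenyl)zinc chloride F11, made from 11 with magnesium and ZnCl2 (decarboxylative Negishi coupling), to return at 12.

**Step 10.** Oxidative addition of the hindered, electron-rich chloride may be slow, leaving the indanone enolate to self-condense or the chloride to be reduced. The fallback reverses the polarity. It sets out from 12 and 20. Miyaura borylation of 12 (Pd2(dba)3, XPhos, B2pin2, KOAc) gives the pinacol boronate F12. Bromination of 20 with PhNMe3Br3 gives the 2-bromo indanone F13. Nickel-catalysed Suzuki-type arylation of the α-bromo ketone with F12 and K3PO4, followed by equilibration at C2, returns to the route at 21.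

## Further compounds

F1 | step 4 | (2-configuration as in 7)-5-chloro-3-(hydroxyimino)-7-methoxy-2-(4-methoxyphenyl)chroman-4-one | O=C1C(=NO)[C@H](c2ccc(OC)cc2)Oc2cc(OC)cc(Cl)c21
F2 | step 4 | (2-configuration as in 7)-5-chloro-3-diazo-7-methoxy-2-(4-methoxyphenyl)chroman-4-one | O=C1C(=[N+]=[N-])[C@H](c2ccc(OC)cc2)Oc2cc(OC)cc(Cl)c21
F3 | step 4 | methyl (2R,3S)-4-chloro-6-methoxy-2-(4-methoxyphenyl)-2,3-dihydrobenzofuran-3-carboxylate (2,3-cis) | COC(=O)[C@@H]1[C@H](c2ccc(OC)cc2)Oc2cc(OC)cc(Cl)c21
F4 | step 16 | C3 carboxylic acid corresponding to 25 (configuration as in 25) | COc1ccc(cc1)[C@H]1[C@@H](c2cc(OC)cc3O[C@@H](c4ccc(OC)cc4)[C@H](c4cc(OC)cc(OC)c4)c23)[C@H](C(=O)O)c2cc(OC)cc(OC)c21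
F5 | step 16 | eight-membered aryl ketone (28 with C=O at Cm in place of CH(4-methoxyphenyl)) | COc1ccc([C@@H]2c3c(OC)cc(OC)cc3[C@H]3C(=O)c4c(OC)cc(OC)cc4[C@@H]4c5c(cc(OC)cc5[C@H]23)O[C@H]4c2ccc(OC)cc2)cc1
F6 | step 16 | tertiary carbinol at Cm (28 with OH in place of H at Cm, either epimer) | COc1ccc([C@@H]2c3c(OC)cc(OC)cc3[C@H]3C(O)(c4ccc(OC)cc4)c4c(OC)cc(OC)cc4[C@@H]4c5c(cc(OC)cc5[C@H]23)O[C@H]4c2ccc(OC)cc2)cc1
F7 | step 12 | enol triflate of 21 (C1=C2 double bond, C3 configured as in 21) | FC(F)(F)S(=O)(=O)OC1=C(c2cc(OC)cc3O[C@@H](c4ccc(OC)cc4)[C@H](c4cc(OC)cc(OC)c4)c23)[C@H](CO[Si](c2ccccc2)(c2ccccc2)C(C)(C)C)c2cc(OC)cc(OC)c21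
F8 | step 12 | 1-(4-methoxyphenyl)indene silyl ether (C1=C2 double bond, C3 configured as in 21) | COc1ccc(cc1)C1=C(c2cc(OC)cc3O[C@@H](c4ccc(OC)cc4)[C@H](c4cc(OC)cc(OC)c4)c23)[C@H](CO[Si](c2ccccc2)(c2ccccc2)C(C)(C)C)c2cc(OC)cc(OC)c21
F9 | step 12 | 1-(4-methoxyphenyl)indenyl methanol (C1=C2 double bond, C3 configured as in 21) | COc1ccc(cc1)C1=C(c2cc(OC)cc3O[C@@H](c4ccc(OC)cc4)[C@H](c4cc(OC)cc(OC)c4)c23)[C@H](CO)c2cc(OC)cc(OC)c21
F10 | step 6 | 1,3-dioxoisoindolin-2-yl (2R,3R)-4-chloro-6-methoxy-2-(4-methoxyphenyl)-2,3-dihydrobenzofuran-3-carboxylate | O=C(ON1C(=O)c2ccccc2C1=O)[C@H]1[C@H](c2ccc(OC)cc2)Oc2cc(OC)cc(Cl)c21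
F11 | step 6 | (3,5-dimethoxyphenyl)zinc chloride | COc1cc([Zn]Cl)cc(OC)c1
F12 | step 10 | pinacol boronate of 12 (Bpin in place of Cl, 2R,3R) | COc1cc(OC)cc(c1)[C@H]1[C@H](c2ccc(OC)cc2)Oc2cc(OC)cc(B3OC(C)(C)C(C)(C)O3)c21
F13 | step 10 | 2-bromo derivative of 20 (C3 as in 20, C2 either epimer) | O=C1C(Br)[C@H](CO[Si](c2ccccc2)(c2ccccc2)C(C)(C)C)c2cc(OC)cc(OC)c21
A1 | alternative 1 | 2-diazo-1-{5-[(tert-butyldimethylsilyloxy)(4-methoxyphenyl)methyl]-4-(3,5-dimethoxyphenyl)-3-(4-methoxyphenyl)cyclopent-1-en-1-yl}ethan-1-one (configured as in A3) | COc1ccc([C@@H]2C=C(C(=O)C=[N+]=[N-])[C@@H]([C@H](O[Si](C)(C)C(C)(C)C)c3ccc(OC)cc3)[C@@H]2c2cc(OC)cc(OC)c2)cc1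
A2 | alternative 1 | (triisopropylsilyloxy)acetylene | C#CO[Si](C(C)C)(C(C)C)C(C)C
A3 | alternative 1 | indane with ring A as resorcinol mono(triisopropylsilyl) ether | COc1ccc([C@@H]2c3c(O)cc(O[Si](C(C)C)(C(C)C)C(C)C)cc3[C@@H]([C@H](O[Si](C)(C)C(C)(C)C)c3ccc(OC)cc3)[C@@H]2c2cc(OC)cc(OC)c2)cc1
A4 | alternative 2 | tetracyclic β-keto ester (six-membered keto ester ring fused to the indane C2–C3 bond and to ring C, configured as in A6) | COc1ccc([C@@H]2c3c(OC)cc(OC)cc3[C@H]3C(=O)C(C(=O)OC)c4c(OC)cc(OC)cc4[C@H]23)cc1
A5 | alternative 2 | 3,5-dimethoxy-2-(trimethylsilyl)phenyl trifluoromethanesulfonate | COc1cc(OC)c([Si](C)(C)C)c(OS(=O)(=O)C(F)(F)F)c1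
A6 | alternative 2 | ring-expanded eight-membered aryl ketone with ester on C3' | COc1ccc([C@@H]2c3c(OC)cc(OC)cc3[C@H]3C(=O)c4c(OC)cc(OC)cc4[C@@H](C(=O)OC)c4c(OC)cc(OC)cc4[C@H]23)cc1
A7 | alternative 3 | 3-{[(1R,2R)-2-(3,5-dimethoxyphenyl)-1-(4-methoxyphenyl)-4-(trimethylsilyl)but-3-yn-1-yl]oxy}-2H-pyran-2-one | O=c1occcc1O[C@@H](c1ccc(OC)cc1)[C@@H](C#C[Si](C)(C)C)c1cc(OC)cc(OC)c1
A8 | alternative 3 | (2R,3R)-3-(3,5-dimethoxyphenyl)-2-(4-methoxyphenyl)-4-(trimethylsilyl)-2,3-dihydrobenzofuran | C[Si](C)(C)c1cccc2O[C@@H](c3ccc(OC)cc3)[C@H](c3cc(OC)cc(OC)c3)c12
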